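Feature: the oxepine ring (O2'–C2'–C1'–C2–C3–CH2–CH) has one ring bond joining two sp3 carbons, CH2–CH(O), and its CH(O) end is the only stereocentre. Written as C=C, it becomes an achiral cyclic aryl enol ether.
Last ring: the 2,2-dimethylpyran on O7/C8 ⇒ 7-O-(1,1-dimethylpropargyl) ether (aromatic Claisen cascade), installed only after all hydrogenations.
Stereocentre ⇒ enantioselective hydrogenation of the ring enol ether; ring C=C ⇒ ring-closing metathesis of a 3-vinyl group with a 2'-O–C(=CH2)–CMe2OH enol ether.
Enol ether ⇒ copper-catalysed O-vinylation of the 2'-phenol; 3-vinyl ⇒ Suzuki coupling of a 3-iodoflavone; flavone ⇒ Baker–Venkataraman diketone from 2,4,6-trihydroxyacetophenone and methyl 2,4-dihydroxybenzoate.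
Ring order: pyranone ring C, oxepine, dimethylpyran. Protecting groups: Bn on O7 (hydrogenolysis), MOM on O5 and O4' (last step), SEM on O2' (fluoride).

Key step: step 14

Remark: flavone numbering is used from 10 on (O1, C2, C3, C4=O, ring A C5–C8, ring B primed); MOM = CH2OCH3, SEM = CH2OCH2CH2SiMe3, Bn = CH2Ph; 13, 16 and 22 are bought.
Assumption: the sense of induction in step 15 is taken from the quadrant model for iridium phosphine–oxazoline catalysts; should a test hydrogenation show the opposite sense, the (R)-ligand takes the place of the (S)-ligand.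

Step 1
Reactants: 1 2,4,6-trihydroxyacetophenone
Product: 2 1-[4-(benzyloxy)-2,6-dihydroxyphenyl]ethan-1-one
Conditions: BnBr (1.0 equiv), K2CO3 (1.1 equiv), acetone, reflux
Reagents that add atoms: benzyl bromide, BrCc1ccccc1
Why: Williamson etherification; the 4-hydroxyl is the only one not hydrogen-bonded to the acetyl carbonyl and is the most acidic, so one equivalent of benzyl bromide should react there first.

Step 2
Reactants: 2 1-[4-(benzyloxy)-2,6-dihydroxyphenyl]ethan-1-one
Product: 3 1-[4-(benzyloxy)-2-hydroxy-6-(methoxymethoxy)phenyl]ethan-1-one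
Conditions: MOMCl (1.1 equiv), K2CO3, acetone, 0 °C to rt
Reagents that add atoms: chloromethyl methyl ether, COCCl
Why: Williamson-type O-alkylation; the two remaining hydroxyls are equivalent, and once one is capped the other is locked in a strong chelate to the ketone and should resist a second alkylation under K2CO3.

Step 3
Reactants: 4 methyl 2,4-dihydroxybenzoate
Product: 5 methyl 2-hydroxy-4-(methoxymethoxy)benzoate
Conditions: MOMCl (1.05 equiv), K2CO3, acetone, rt
Reagents that add atoms: chloromethyl methyl ether, COCCl
Why: Selective O-alkylation; the 4-hydroxyl is free while the 2-hydroxyl is hydrogen-bonded to the ester carbonyl, so a weak base and one equivalent of MOMCl should cap O4 only.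

Step 4
Reactants: 5 methyl 2-hydroxy-4-(methoxymethoxy)benzoate
Product: 6 methyl 4-(methoxymethoxy)-2-{[2-(trimethylsilyl)ethoxy]methoxy}benzoate
Conditions: NaH, DMF, 0 °C; SEMCl, 0 °C to rt
Reagents that add atoms: 2-(trimethylsilyl)ethoxymethyl chloride, C[Si](C)(C)CCOCCl
Why: Williamson-type alkylation of the sodium phenoxide; SEM is chosen for O2 because fluoride will later remove it without touching MOM, benzyl or a vinyl group.

Step 5
Reactants: 6 methyl 4-(methoxymethoxy)-2-{[2-(trimethylsilyl)ethoxy]methoxy}benzoate
Product: 7 4-(methoxymethoxy)-2-{[2-(trimethylsilyl)ethoxy]methoxy}benzoic acid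
Conditions: LiOH, THF–MeOH–H2O, 50 °C; then 1 M HCl to pH 4, 0 °C
Reagents that add atoms: lithium hydroxide, [Li+].[OH-]
Why: Ester saponification under basic conditions to which both acetals are inert; the brief cold acidification only protonates the carboxylate.

Step 6
Reactants: 3 1-[4-(benzyloxy)-2-hydroxy-6-(methoxymethoxy)phenyl]ethan-1-one; 7 4-(methoxymethoxy)-2-{[2-(trimethylsilyl)ethoxy]methoxy}benzoic acid
Product: 8 2-acetyl-5-(benzyloxy)-3-(methoxymethoxy)phenyl 4-(methoxymethoxy)-2-{[2-(trimethylsilyl)ethoxy]methoxy}benzoate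
Conditions: DCC, DMAP (20 mol %), CH2Cl2, rt
Reagents that add atoms: none
Why: Steglich esterification; the acylpyridinium species acylates even the chelated ortho-hydroxyl of 3, the only free OH present, under neutral conditions that spare the acetals.

Step 7
Reactants: 8 2-acetyl-5-(benzyloxy)-3-(methoxymethoxy)phenyl 4-(methoxymethoxy)-2-{[2-(trimethylsilyl)ethoxy]methoxy}benzoate
Product: 9 1-[4-(benzyloxy)-2-hydroxy-6-(methoxymethoxy)phenyl]-3-[4-(methoxymethoxy)-2-{[2-(trimethylsilyl)ethoxy]methoxy}phenyl]propane-1,3-dione
Conditions: KOH (powder), pyridine, 50 °C; then AcOH–ice water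
Reagents that add atoms: none
Why: Baker–Venkataraman rearrangement; the methyl ketone enolate attacks the neighbouring aryl ester intramolecularly and the aroyl group moves from O to C, driven by formation of the stabilised diketonate and phenoxide.

Step 8
Reactants: 9 1-[4-(benzyloxy)-2-hydroxy-6-(methoxymethoxy)phenyl]-3-[4-(methoxymethoxy)-2-{[2-(trimethylsilyl)ethoxy]methoxy}phenyl]propane-1,3-dione
Product: 10 7-(benzyloxy)-5-(methoxymethoxy)-2-[4-(methoxymethoxy)-2-{[2-(trimethylsilyl)ethoxy]methoxy}phenyl]-4H-chromen-4-one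
Conditions: NaOAc, AcOH, 100 °C
Reagents that add atoms: none
Why: Cyclodehydration of an o-hydroxyaryl 1,3-diketone; only ring A carries a free phenol, so closure onto the ring-B carbonyl is the only mode open, and buffered anhydrous acetic acid should be too weak to cleave aryl MOM or SEM acetals, which need aqueous mineral acid.

Step 9
Reactants: 10 7-(benzyloxy)-5-(methoxymethoxy)-2-[4-(methoxymethoxy)-2-{[2-(trimethylsilyl)ethoxy]methoxy}phenyl]-4H-chromen-4-one
Product: 12 7-(benzyloxy)-3-iodo-5-(methoxymethoxy)-2-[4-(methoxymethoxy)-2-{[2-(trimethylsilyl)ethoxy]methoxy}phenyl]-4H-chromen-4-one, via 3-lithioflavone 11 (not isolated)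
Conditions: LiN(iPr)2 (1.3 equiv), THF, −78 °C; then I2, −78 °C to rt
Reagents that add atoms: iodine, II; lithium diisopropylamide, [Li+].CC(C)[N-]C(C)C (lithium of 11 only)
Why: Deprotonation of the flavone C3–H (the most acidic C–H, with lithium held by the C4 carbonyl) followed by iodinolysis places the halogen at C3 whatever the arene electronics, whereas an electrophilic halogenation of the diketone or the flavone would attack the phloroglucinol-type ring A.

Step 10
Reactants: 12 7-(benzyloxy)-3-iodo-5-(methoxymethoxy)-2-[4-(methoxymethoxy)-2-{[2-(trimethylsilyl)ethoxy]methoxy}phenyl]-4H-chromen-4-one; 13 potassium vinyltrifluoroborate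
Product: 14 7-(benzyloxy)-3-ethenyl-5-(methoxymethoxy)-2-[4-(methoxymethoxy)-2-{[2-(trimethylsilyl)ethoxy]methoxy}phenyl]-4H-chromen-4-one
Conditions: PdCl2(dppf)·CH2Cl2 (5 mol %), Cs2CO3, THF–H2O 9:1, 70 °C
Reagents that add atoms: none
Why: Suzuki–Miyaura coupling by oxidative addition of zerovalent palladium into the C3–I bond, transmetalation from the slowly hydrolysed vinyltrifluoroborate and reductive elimination; O2' stays protected here so that it cannot close onto C3 to a benzofuran.

Step 11
Reactants: 14 7-(benzyloxy)-3-ethenyl-5-(methoxymethoxy)-2-[4-(methoxymethoxy)-2-{[2-(trimethylsilyl)ethoxy]methoxy}phenyl]-4H-chromen-4-one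
Product: 15 7-(benzyloxy)-3-ethenyl-2-[2-hydroxy-4-(methoxymethoxy)phenyl]-5-(methoxymethoxy)-4H-chromen-4-one
Conditions: Bu4NF (3 equiv), THF, 60 °C; then AcOH
Reagents that add atoms: none
Why: Fluoride attacks silicon and the SEM group fragments by β-elimination to release the 2'-phenoxide, while MOM and benzyl ethers and the vinyl group are inert to fluoride.

Step 12
Reactants: 16 3-methylbuta-1,2-diene
Product: 17 3-bromo-2-methylbut-3-en-2-ol
Conditions: NBS, acetone–H2O, 0 °C
Reagents that add atoms: N-bromosuccinimide, O=C1CCC(=O)N1Br; water, O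
Why: Bromohydroxylation of an allene; bromine adds to the central carbon through the bromonium ion of the more substituted double bond and water opens it at the tertiary terminus, which avoids acid treatment of an ionisable tertiary propargylic alcohol and leaves a vinyl bromide too electron-poor to react again.

Step 13
Reactants: 15 7-(benzyloxy)-3-ethenyl-2-[2-hydroxy-4-(methoxymethoxy)phenyl]-5-(methoxymethoxy)-4H-chromen-4-one; 17 3-bromo-2-methylbut-3-en-2-ol
Product: 18 7-(benzyloxy)-3-ethenyl-2-{2-[(3-hydroxy-3-methylbut-1-en-2-yl)oxy]-4-(methoxymethoxy)phenyl}-5-(methoxymethoxy)-4H-chromen-4-one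
Conditions: CuI (20 mol %), N,N-dimethylglycine (40 mol %), Cs2CO3, 17 (2.5 equiv), 1,4-dioxane, 90 °C; chromatography on Et3N-washed silica
Reagents that add atoms: none
Why: Ullmann-type C–O coupling of a phenoxide with an alkenyl bromide under CuI/amino-acid catalysis, which keeps the double bond where the halide was; 15 has a single free phenol and no halide, and the hindered tertiary hydroxyl of 17 should not compete as a nucleophile.

Step 14
Reactants: 18 7-(benzyloxy)-3-ethenyl-2-{2-[(3-hydroxy-3-methylbut-1-en-2-yl)oxy]-4-(methoxymethoxy)phenyl}-5-(methoxymethoxy)-4H-chromen-4-one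
Product: 19 7-(benzyloxy)-5,4'-bis(methoxymethoxy)flavone bridged from C3 to O2' by CH=C[C(CH3)2OH] (CH on C3), an achiral benzoxepine enol ether
Conditions: RuCl2(=CHPh)(PCy3)(H2IMes) (second-generation Grubbs catalyst, 10 mol %), toluene (2 mM), 80 °C, argon sparge
Reagents that add atoms: none
Why: The ruthenium benzylidene first exchanges with the unhindered monosubstituted 3-vinyl group; the chromonyl alkylidene then adds in a [2+2] sense to the neighbouring CH2=C(OAr) bond with ruthenium on the CH2 end, and cycloreversion releases the ring alkene and Ru=CH2, which carries the chain while ethene is swept out. The closest known reaction type is enol ether–olefin ring-closing metathesis with N-heterocyclic-carbene ruthenium catalysts, as used for benzofurans and 4H-chromenes from aryl vinyl ethers, for seven-membered cyclic enol ethers and for 1,1-disubstituted olefins bearing a tert-alkyl group. The oxepine closes as a seven-membered ring by forming the C=C bond between the carbon on C3 and the oxygen-bearing carbon; five of its seven atoms already sit in the twisted C3=C2–C1'=C2'–O array, so the two alkenes are held within reach and high dilution disfavours oligomers. No stereocentre is formed and the ring size allows only the cis ring alkene, so 19 should be a single achiral compound. The selectivity needed is initiation at the vinyl group and not at the enol ether, which would give an inert Fischer-type carbene; the enol ether is 1,1-disubstituted and flanked by a quaternary carbon, so it should only be reached intramolecularly at its CH2 terminus. Benzyl and MOM ethers, the free tertiary alcohol and the tetrasubstituted C2=C3 bond of the chromone are not substrates for the catalyst.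

Step 15
Reactants: 19 7-(benzyloxy)-5,4'-bis(methoxymethoxy)flavone bridged from C3 to O2' by CH=C[C(CH3)2OH]
Product: 20 (R)-dihydro derivative of 19 with the bridge C3–CH2–CH[C(CH3)2OH]–O2' and an (R)-configured CH
Conditions: H2 (50 bar), [Ir(cod)(L)]BArF (3 mol %), L = (S)-4-tert-butyl-2-[2-(di-o-tolylphosphanyl)phenyl]-4,5-dihydrooxazole, BArF = B[3,5-(CF3)2C6H3]4, CH2Cl2, rt
Reagents that add atoms: none
Why: Proposed new method: iridium phosphine–oxazoline catalysts hydrogenate trisubstituted alkenes through an iridium hydride–alkene complex in which the alkene binds with its vinylic hydrogen in the quadrant blocked by the oxazoline tert-butyl group, so that migratory insertion and reductive elimination deliver both hydrogens to one face; the closest known reaction type is the enantioselective hydrogenation of 2-substituted 4H-chromenes and acyclic aryl enol ethers with such catalysts, and the extension lies in the seven-membered ring, the conjugation with the chromone and the adjacent tertiary carbinol; with CMe2OH trans and OAr cis to the chromone carbon the quadrant model predicts the (R)-centre for the (S)-ligand, while the tetrasubstituted chromone alkene and the benzyl ether should be left alone.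

Step 16
Reactants: 20 (R)-dihydro derivative of 19
Product: 21 (R)-7-hydroxy compound (20 without the benzyl group)
Conditions: H2 (1 atm), Pd/C (10 wt %), EtOAc–MeOH, rt
Reagents that add atoms: none
Why: Hydrogenolysis of the benzylic C–O bond on palladium; the only alkene left is the tetrasubstituted chromone C2=C3 bond, which should resist these conditions together with the MOM acetals and the non-benzylic C–O bond at the stereocentre.

Step 17
Reactants: 21 (R)-7-hydroxy compound; 22 3-chloro-3-methylbut-1-yne
Product: 23 (R)-7-[(2-methylbut-3-yn-2-yl)oxy] ether of 21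
Conditions: K2CO3, KI (20 mol %), CuI (5 mol %), DMF, 60 °C
Reagents that add atoms: none
Why: Copper-assisted O-alkylation of a phenoxide with a tertiary propargylic chloride; O7 is the only free phenol because O5 and O4' carry MOM, and K2CO3 does not deprotonate the tertiary alcohol.

Step 18
Reactants: 23 (R)-7-[(2-methylbut-3-yn-2-yl)oxy] ether of 21
Product: 25 (R)-5,4'-bis-O-(methoxymethyl) ether of the target (2,2-dimethyl-2H-pyran fused at O7/C8), via 8-allenyl-7-phenol 24 (not isolated)
Conditions: N,N-diethylaniline, 160 °C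
Reagents that add atoms: none
Why: Aromatic propargyl Claisen rearrangement, enolisation to 24, 1,5-hydrogen shift and oxa-6π electrocyclisation; migration to C8 keeps the C4a=C8a bond and hence the 4-pyranone conjugation in the dienone stage and avoids the MOM-flanked C6, as with 7-propargyloxychromones and 5-alkoxy-7-propargyloxycoumarins that give angular pyrans, and the stereocentre carries no acidic hydrogen and takes no part.

Step 19
Reactants: 25 (R)-5,4'-bis-O-(methoxymethyl) ether of the target
Product: 26 target CNP0329736.1, the (R)-oxepinoflavone with 5-OH, 4'-OH and the 7,8-fused 2,2-dimethylpyran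
Conditions: HCl (1 M in MeOH–THF), 45 °C
Reagents that add atoms: none
Why: Acid-catalysed acetal exchange with methanol frees O5 (helped by the peri carbonyl) and O4'; dilute acid at mild temperature should spare the 2,2-dimethylchromene, the non-activated tertiary alcohol and the secondary alkyl aryl ether at the (R)-centre.

Compound list
1 | 2,4,6-trihydroxyacetophenone | CC(=O)c1c(O)cc(O)cc1O | starting material
2 | 1-[4-(benzyloxy)-2,6-dihydroxyphenyl]ethan-1-one | CC(=O)c1c(O)cc(OCc2ccccc2)cc1O | intermediate
3 | 1-[4-(benzyloxy)-2-hydroxy-6-(methoxymethoxy)phenyl]ethan-1-one | CC(=O)c1c(O)cc(OCc2ccccc2)cc1OCOC | intermediate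
4 | methyl 2,4-dihydroxybenzoate | COC(=O)c1ccc(O)cc1O | starting material
5 | methyl 2-hydroxy-4-(methoxymethoxy)benzoate | COC(=O)c1ccc(OCOC)cc1O | intermediate
6 | methyl 4-(methoxymethoxy)-2-{[2-(trimethylsilyl)ethoxy]methoxy}benzoate | COC(=O)c1ccc(OCOC)cc1OCOCC[Si](C)(C)C | intermediate
7 | 4-(methoxymethoxy)-2-{[2-(trimethylsilyl)ethoxy]methoxy}benzoic acid | OC(=O)c1ccc(OCOC)cc1OCOCC[Si](C)(C)C | intermediate
8 | 2-acetyl-5-(benzyloxy)-3-(methoxymethoxy)phenyl 4-(methoxymethoxy)-2-{[2-(trimethylsilyl)ethoxy]methoxy}benzoate | CC(=O)c1c(OC(=O)c2ccc(OCOC)cc2OCOCC[Si](C)(C)C)cc(OCc2ccccc2)cc1OCOC | intermediate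
9 | 1-[4-(benzyloxy)-2-hydroxy-6-(methoxymethoxy)phenyl]-3-[4-(methoxymethoxy)-2-{[2-(trimethylsilyl)ethoxy]methoxy}phenyl]propane-1,3-dione | O=C(CC(=O)c1ccc(OCOC)cc1OCOCC[Si](C)(C)C)c1c(O)cc(OCc2ccccc2)cc1OCOC | intermediate
10 | 7-(benzyloxy)-5-(methoxymethoxy)-2-[4-(methoxymethoxy)-2-{[2-(trimethylsilyl)ethoxy]methoxy}phenyl]-4H-chromen-4-one | O=c1cc(-c2ccc(OCOC)cc2OCOCC[Si](C)(C)C)oc2cc(OCc3ccccc3)cc(OCOC)c12 | intermediate
11 | 3-lithio derivative of 10 | [Li]c1c(-c2ccc(OCOC)cc2OCOCC[Si](C)(C)C)oc2cc(OCc3ccccc3)cc(OCOC)c2c1=O | intermediate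
12 | 3-iodo derivative of 10 | Ic1c(-c2ccc(OCOC)cc2OCOCC[Si](C)(C)C)oc2cc(OCc3ccccc3)cc(OCOC)c2c1=O | intermediate
13 | potassium vinyltrifluoroborate | [K+].C=C[B-](F)(F)F | starting material
14 | 3-ethenyl derivative of 10 | C=Cc1c(-c2ccc(OCOC)cc2OCOCC[Si](C)(C)C)oc2cc(OCc3ccccc3)cc(OCOC)c2c1=O | intermediate
15 | 7-(benzyloxy)-3-ethenyl-2-[2-hydroxy-4-(methoxymethoxy)phenyl]-5-(methoxymethoxy)-4H-chromen-4-one | C=Cc1c(-c2ccc(OCOC)cc2O)oc2cc(OCc3ccccc3)cc(OCOC)c2c1=O | intermediate
16 | 3-methylbuta-1,2-diene | CC(C)=C=C | starting material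
17 | 3-bromo-2-methylbut-3-en-2-ol | CC(C)(O)C(Br)=C | intermediate
18 | 7-(benzyloxy)-3-ethenyl-2-{2-[(3-hydroxy-3-methylbut-1-en-2-yl)oxy]-4-(methoxymethoxy)phenyl}-5-(methoxymethoxy)-4H-chromen-4-one (metathesis precursor, achiral) | C=Cc1c(-c2ccc(OCOC)cc2OC(=C)C(C)(C)O)oc2cc(OCc3ccccc3)cc(OCOC)c2c1=O | intermediate
19 | 7-(benzyloxy)-5,4'-bis(methoxymethoxy)flavone bridged C3–CH=C[C(CH3)2OH]–O2' (cyclic enol ether, achiral) | CC(C)(O)C1=Cc2c(oc3cc(OCc4ccccc4)cc(OCOC)c3c2=O)-c2ccc(OCOC)cc2O1 | intermediate
20 | (R)-7-(benzyloxy)-5,4'-bis(methoxymethoxy)flavone bridged C3–CH2–CH[C(CH3)2OH]–O2' | CC(C)(O)[C@H]1Cc2c(oc3cc(OCc4ccccc4)cc(OCOC)c3c2=O)-c2ccc(OCOC)cc2O1 | intermediate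
21 | (R)-7-hydroxy analogue of 20 | CC(C)(O)[C@H]1Cc2c(oc3cc(O)cc(OCOC)c3c2=O)-c2ccc(OCOC)cc2O1 | intermediate
22 | 3-chloro-3-methylbut-1-yne | CC(C)(Cl)C#C | starting material
23 | (R)-7-[(2-methylbut-3-yn-2-yl)oxy] ether of 21 | CC(C)(O)[C@H]1Cc2c(oc3cc(OC(C)(C)C#C)cc(OCOC)c3c2=O)-c2ccc(OCOC)cc2O1 | intermediate
24 | (R)-7-hydroxy-8-(3-methylbuta-1,2-dien-1-yl) isomer of 23 | CC(C)=C=Cc1c(O)cc(OCOC)c2c(=O)c3c(oc12)-c1ccc(OCOC)cc1O[C@@H](C(C)(C)O)C3 | intermediate
25 | (R)-5,4'-bis-O-(methoxymethyl) ether of the target | CC1(C)C=Cc2c(cc(OCOC)c3c(=O)c4c(oc23)-c2ccc(OCOC)cc2O[C@@H](C(C)(C)O)C4)O1 | intermediate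
26 | CNP0329736.1, (R)-configured | CC1(C)C=Cc2c(cc(O)c3c(=O)c4c(oc23)-c2ccc(O)cc2O[C@@H](C(C)(C)O)C4)O1 | target

Total step count: 19. Longest linear sequence: 16 steps (4 to 26 through steps 3–11 and 13–19).

Steps most likely to fail

Risk 1 (step 15): facial discrimination may be poor because the neighbouring hydroxyl can bind iridium and override the quadrant control. Turnover on the hindered, conjugated enol ether may be slow, and the acidic iridium hydrides may ionise the enol ether or the tertiary allylic alcohol. Fallback by resolution instead of asymmetric catalysis, setting out from 19: hydrogenation over Pd/C (10 wt %, H2, EtOAc–MeOH) should saturate the enol ether from both faces and remove the benzyl group in the same operation, giving the racemic phenol F1. Preparative chromatography on a cellulose- or amylose-carbamate chiral stationary phase then separates the (S)-enantiomer F2, which is set aside, from the (R)-enantiomer, which is 21, where the route is rejoined.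

Risk 2 (step 14): the alkylidene formed on the vinyl group may be held by chelation to the C4 carbonyl, and attack on the hindered enol ether may be too slow. Vinyl homocoupling and catalyst decay could then take over. Fallback that closes the oxepine at the O–CH bond instead of the C=C bond, setting out from diketone 9:
- C-alkylation with prenyl bromide (K2CO3, acetone) gives the 2-prenyl diketone F3.
- NaOAc/AcOH closes it to the 3-prenylflavone F4.
- Shi epoxidation with the L-fructose-derived ketone (KHSO5, K2CO3 buffer, MeCN–dimethoxymethane–H2O, 0 °C) oxidises the only electron-rich alkene to the (S)-epoxide F5.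
- Bu4NF (THF, 60 °C) frees the 2'-phenoxide, which opens the epoxide at its secondary carbon (7-exo-tet, inversion) to the (R)-ether.

The route is rejoined at 20.

Risk 3 (step 13): coupling of a hindered, electron-poor phenoxide with a hindered 1,1-disubstituted alkenyl bromide may stall. Loss of HBr from the bromide and thermal decay of the vinylchromone would then compete. Fallback that builds the enol ether by carbonyl chemistry, setting out from 15:
- O–H insertion of the carbenoid from methyl 2-diazo-2-(dimethoxyphosphoryl)acetate (Rh2(OAc)4, toluene, 80 °C) gives the aryloxy phosphonate F6.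
- Horner–Wadsworth–Emmons reaction with aqueous formaldehyde (K2CO3, THF) gives the methyl 2-aryloxyacrylate F7.
- MeMgBr (3 equiv, THF, −40 °C) adds twice to the ester, which should react ahead of the vinylogous-ester carbonyl of the fully substituted chromone.

The route is rejoined at 18.

Further compounds
F1 | step 15 | racemic 21 | CC(C)(O)C1Cc2c(oc3cc(O)cc(OCOC)c3c2=O)-c2ccc(OCOC)cc2O1
F2 | step 15 | (S)-enantiomer of 21 | CC(C)(O)[C@@H]1Cc2c(oc3cc(O)cc(OCOC)c3c2=O)-c2ccc(OCOC)cc2O1
F3 | step 14 | 2-(3-methylbut-2-en-1-yl) derivative of diketone 9 (racemic, epimerisable) | O=C(C(CC=C(C)C)C(=O)c1ccc(OCOC)cc1OCOCC[Si](C)(C)C)c1c(O)cc(OCc2ccccc2)cc1OCOC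
F4 | step 14 | 3-(3-methylbut-2-en-1-yl) derivative of flavone 10 | CC(C)=CCc1c(-c2ccc(OCOC)cc2OCOCC[Si](C)(C)C)oc2cc(OCc3ccccc3)cc(OCOC)c2c1=O
F5 | step 14 | 3-{[(2S)-3,3-dimethyloxiran-2-yl]methyl} derivative of flavone 10 | CC1(C)O[C@H]1Cc1c(-c2ccc(OCOC)cc2OCOCC[Si](C)(C)C)oc2cc(OCc3ccccc3)cc(OCOC)c2c1=O
F6 | step 13 | methyl 2-(dimethoxyphosphoryl)-2-(aryloxy)acetate formed at O2' of 15 (racemic) | C=Cc1c(-c2ccc(OCOC)cc2OC(C(=O)OC)P(=O)(OC)OC)oc2cc(OCc3ccccc3)cc(OCOC)c2c1=O
F7 | step 13 | methyl 2-(aryloxy)acrylate formed at O2' of 15 | C=Cc1c(-c2ccc(OCOC)cc2OC(=C)C(=O)OC)oc2cc(OCc3ccccc3)cc(OCOC)c2c1=O
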